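**Retrosynthetic overview**
1. The last cut is the bond between the CH2 on C2 of the chromone and ring B (the benzoic acid ring). A 2-(bromomethyl)chromone is joined to a fully benzylated ring B arylboronate by sp3–sp2 Suzuki–Miyaura coupling, and one hydrogenolysis then frees the three phenols and the acid.
2. The CH2Br group is the reduced and brominated form of a carboxyl on C2, so the ring A/pyranone half goes back to 5-heptyl-7-hydroxy-4-oxo-4H-chromene-2-carboxylic acid.
3. The key cut is the C4–C4a bond. C4a of ring A (the benzo ring) lies para to the C7 hydroxyl and next to C8a, the carbon bearing O1. It is therefore the most nucleophilic carbon within reach of an acyl cation tethered through O1–C2=C3.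
4. The precursor, (Z)-2-(3-heptyl-5-hydroxyphenoxy)but-2-enedioic acid, comes from 5-heptylresorcinol and dimethyl acetylenedicarboxylate (O1–C2 bond by oxa-Michael addition, then saponification). The ring B boronate comes from 5-bromoresorcinol by benzylation, formylation, oxidation, esterification and borylation.
5. Rings A and B are bought, and the pyranone is the only ring made (step 3). The target has no stereocentre.

Key step: step 3

Assumption: the oxa-Michael adduct of step 1 is drawn as its Z (aryloxyfumarate) isomer; any E isomer formed alongside is carried on unseparated, because the strong acid of step 3 equilibrates the two geometries.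

**Step 1**
Reactants: 1 5-heptylbenzene-1,3-diol (5-heptylresorcinol); 2 dimethyl but-2-ynedioate (dimethyl acetylenedicarboxylate)
Product: 3 dimethyl (Z)-2-(3-heptyl-5-hydroxyphenoxy)but-2-enedioate
Conditions: 1 (3 equiv), 2 (1 equiv, slow addition), DABCO (10 mol %), CH2Cl2, 0 °C → rt; excess 1 recovered by chromatography
Reagents that add atoms: none
Why: Amine-catalysed oxa-Michael addition of a phenol to an activated alkyne forms the O1–C2 bond, anti addition places the aryloxy group cis to the distal ester (Z geometry), and the threefold excess of the symmetric diol keeps the second hydroxyl free.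

**Step 2**
Reactants: 3 dimethyl (Z)-2-(3-heptyl-5-hydroxyphenoxy)but-2-enedioate
Product: 4 (Z)-2-(3-heptyl-5-hydroxyphenoxy)but-2-enedioic acid
Conditions: NaOH (2 M aq, 5 equiv), THF–MeOH, rt → 50 °C; then 2 M HCl to pH 1
Reagents that add atoms: sodium hydroxide [Na+].[OH-]
Why: Saponification (acyl–oxygen cleavage) of the two methyl esters leaves the aryl vinyl ether intact, because the aryloxide is a poor leaving group once the free phenol is ionised, and acidification delivers the diacid.

**Step 3**
Reactants: 4 (Z)-2-(3-heptyl-5-hydroxyphenoxy)but-2-enedioic acid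
Product: 5 5-heptyl-7-hydroxy-4-oxo-4H-chromene-2-carboxylic acid
Conditions: P2O5–MeSO3H (1:10 w/w), 0.1 M, rt → 50 °C; then ice–water
Reagents that add atoms: none
Why: The dehydrating acid turns the carboxyl lying cis to the aryloxy group into an acylium ion, which attacks ring A at the carbon flanked by the ether oxygen and the heptyl chain; deprotonation of the σ-complex rearomatises the ring and leaves the new C4–C4a bond. The closest known reaction type is the acid-mediated intramolecular Friedel–Crafts acylation of aryloxyfumaric acids to chromone-2-carboxylic acids, for which H2SO4, polyphosphoric acid and P2O5–MeSO3H are established media; the last is chosen because it neither sulfonates nor oxidises the free phenol. The pyranone closes as a six-membered ring by electrophilic aromatic substitution at carbon, with the enol-ether C2=C3 bond ending up inside the ring, while the carboxyl geminal to the aryloxy group could only close a strained five-membered benzofuranone and so survives as the C2 handle. No stereocentre is created, and any E isomer is brought into the reactive Z geometry by reversible C-protonation of the enol ether. The selectivity needed is between the two ring carbons ortho to the ether oxygen: the wanted one is para to the free hydroxyl (the strongest donor on ring A, since the ether oxygen is drained by two carboxyl groups) and ortho to the chain, whereas the carbon between the two oxygens is ortho to the hydroxyl and para only to the weakly donating chain; small acyl electrophiles (Gattermann, Hoesch, Friedel–Crafts) attack 5-n-alkylresorcinols in this para-to-OH, next-to-chain sense, although bulkier Pechmann-type electrophiles can prefer the other site. The chromone is held in the acid as its 4-hydroxybenzopyrylium ion, so the acylation should not reverse and the kinetic para preference should be retained, while moderate temperature and dilution are meant to sharpen it and suppress intermolecular O-acylation.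

**Step 4**
Reactants: 5 5-heptyl-7-hydroxy-4-oxo-4H-chromene-2-carboxylic acid
Product: 6 benzyl 7-(benzyloxy)-5-heptyl-4-oxo-4H-chromene-2-carboxylate
Conditions: BnBr (2.4 equiv), K2CO3 (3 equiv), DMF, rt → 40 °C
Reagents that add atoms: benzyl bromide BrCc1ccccc1
Why: Williamson etherification of the C7 phenoxide and SN2 alkylation of the carboxylate occur in one operation, giving an ester ready for reduction and a phenol protecting group that falls in the final hydrogenolysis.

**Step 5**
Reactants: 6 benzyl 7-(benzyloxy)-5-heptyl-4-oxo-4H-chromene-2-carboxylate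
Product: 7 7-(benzyloxy)-5-heptyl-2-(hydroxymethyl)-4H-chromen-4-one
Conditions: NaBH4 (1.5 equiv), THF–MeOH (4:1), −10 → 0 °C; then H2O
Reagents that add atoms: none
Why: This is the chemoselective borohydride reduction known for chromone-2-carboxylates, in which the C2 ester is activated by the ring oxygen and the enone while the C4 carbonyl is a vinylogous ester further shielded by the peri heptyl chain, so at low temperature only the ester should be reduced.

**Step 6**
Reactants: 7 7-(benzyloxy)-5-heptyl-2-(hydroxymethyl)-4H-chromen-4-one
Product: 8 7-(benzyloxy)-2-(bromomethyl)-5-heptyl-4H-chromen-4-one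
Conditions: CBr4 (1.3 equiv), PPh3 (1.3 equiv), CH2Cl2, 0 °C
Reagents that add atoms: carbon tetrabromide BrC(Br)(Br)Br
Why: In the Appel reaction the primary alcohol is activated as an alkoxyphosphonium ion and displaced by bromide (SN2) under neutral conditions that leave the chromone and the benzyl ether untouched.

**Step 7**
Reactants: 9 5-bromobenzene-1,3-diol (5-bromoresorcinol)
Product: 10 1,3-bis(benzyloxy)-5-bromobenzene
Conditions: BnBr (2.3 equiv), K2CO3 (3 equiv), DMF, 60 °C
Reagents that add atoms: benzyl bromide BrCc1ccccc1
Why: Double Williamson etherification protects both phenols with groups that tolerate the formylation, oxidation and palladium chemistry ahead and are removed by hydrogenolysis at the end.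

**Step 8**
Reactants: 10 1,3-bis(benzyloxy)-5-bromobenzene
Product: 12 2,4-bis(benzyloxy)-6-bromobenzaldehyde, via aryliminium dichlorophosphate 11 (not isolated)
Conditions: POCl3 (3 equiv), DMF, 0 → 80 °C; then aq NaOAc, rt
Reagents that add atoms: N,N-dimethylformamide CN(C)C=O; water O
Why: Vilsmeier–Haack formylation attacks the carbon para to one benzyloxy group and ortho to the other (next to bromine) rather than the more crowded carbon between the two ethers, as is usual for 3,5-dialkoxybromobenzenes, and aqueous work-up hydrolyses the iminium salt to the aldehyde.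

**Step 9**
Reactants: 12 2,4-bis(benzyloxy)-6-bromobenzaldehyde
Product: 13 2,4-bis(benzyloxy)-6-bromobenzoic acid
Conditions: NaClO2, NaH2PO4, 2-methyl-2-butene, t-BuOH–THF–H2O, rt
Reagents that add atoms: sodium chlorite [Na+].[O-]Cl=O
Why: Pinnick oxidation converts the hindered aldehyde into the acid under buffered conditions, with 2-methyl-2-butene trapping the hypochlorous acid that would otherwise chlorinate the electron-rich ring.

**Step 10**
Reactants: 13 2,4-bis(benzyloxy)-6-bromobenzoic acid
Product: 14 benzyl 2,4-bis(benzyloxy)-6-bromobenzoate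
Conditions: BnBr (1.2 equiv), K2CO3 (1.5 equiv), DMF, rt
Reagents that add atoms: benzyl bromide BrCc1ccccc1
Why: Carboxylate alkylation (SN2 at benzyl bromide) esterifies the di-ortho-substituted acid without any attack at its hindered carbonyl carbon.

**Step 11**
Reactants: 14 benzyl 2,4-bis(benzyloxy)-6-bromobenzoate
Product: 15 benzyl 2,4-bis(benzyloxy)-6-(4,4,5,5-tetramethyl-1,3,2-dioxaborolan-2-yl)benzoate
Conditions: B2pin2 (1.3 equiv), PdCl2(dppf) (5 mol %), KOAc (3 equiv), 1,4-dioxane, 90 °C
Reagents that add atoms: bis(pinacolato)diboron CC1(C)OB(OC1(C)C)B1OC(C)(C)C(C)(C)O1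
Why: In the Miyaura borylation, oxidative addition of the aryl bromide to zerovalent palladium, acetate-assisted transmetalation with B2pin2 and reductive elimination give the pinacol boronate, a sequence that tolerates ortho ester groups well.

**Step 12**
Reactants: 8 7-(benzyloxy)-2-(bromomethyl)-5-heptyl-4H-chromen-4-one; 15 benzyl 2,4-bis(benzyloxy)-6-(4,4,5,5-tetramethyl-1,3,2-dioxaborolan-2-yl)benzoate
Product: 16 benzyl 2,4-bis(benzyloxy)-6-{[7-(benzyloxy)-5-heptyl-4-oxo-4H-chromen-2-yl]methyl}benzoate
Conditions: PdCl2(dppf) (5 mol %), K3PO4 (2.5 equiv), THF–H2O (10:1), degassed, 60 °C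
Reagents that add atoms: none
Why: In this Suzuki–Miyaura sp3–sp2 cross-coupling of a benzylic-type bromide, oxidative addition of the activated C–Br bond to zerovalent palladium is fast, the resulting palladium alkyl has no β-hydrogen, and the mild phosphate base should spare the chromone and the hindered benzyl ester.

**Step 13**
Reactants: 16 benzyl 2,4-bis(benzyloxy)-6-{[7-(benzyloxy)-5-heptyl-4-oxo-4H-chromen-2-yl]methyl}benzoate
Product: 17 siphulin, 2-[(5-heptyl-7-hydroxy-4-oxo-4H-chromen-2-yl)methyl]-4,6-dihydroxybenzoic acid
Conditions: H2 (1 atm), Pd/C (10 wt %), EtOAc–MeOH (1:1), rt, stopped after uptake of 4 equiv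
Reagents that add atoms: none
Why: Catalytic hydrogenolysis cleaves the three benzyl ethers and the benzyl ester at their O–CH2 bonds under neutral conditions at room temperature, which should spare the pseudo-aromatic C2=C3 bond of the chromone and the decarboxylation-prone 2,4-dihydroxybenzoic acid.

**Compound list**
1 | 5-heptylbenzene-1,3-diol | CCCCCCCc1cc(O)cc(O)c1 | starting material
2 | dimethyl but-2-ynedioate | COC(=O)C#CC(=O)OC | starting material
3 | dimethyl (Z)-2-(3-heptyl-5-hydroxyphenoxy)but-2-enedioate | CCCCCCCc1cc(O)cc(O/C(C(=O)OC)=C\C(=O)OC)c1 | intermediate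
4 | (Z)-2-(3-heptyl-5-hydroxyphenoxy)but-2-enedioic acid | CCCCCCCc1cc(O)cc(O/C(C(=O)O)=C\C(=O)O)c1 | intermediate
5 | 5-heptyl-7-hydroxy-4-oxo-4H-chromene-2-carboxylic acid | CCCCCCCc1cc(O)cc2oc(C(=O)O)cc(=O)c12 | intermediate
6 | benzyl 7-(benzyloxy)-5-heptyl-4-oxo-4H-chromene-2-carboxylate | CCCCCCCc1cc(OCc3ccccc3)cc2oc(C(=O)OCc3ccccc3)cc(=O)c12 | intermediate
7 | 7-(benzyloxy)-5-heptyl-2-(hydroxymethyl)-4H-chromen-4-one | CCCCCCCc1cc(OCc3ccccc3)cc2oc(CO)cc(=O)c12 | intermediate
8 | 7-(benzyloxy)-2-(bromomethyl)-5-heptyl-4H-chromen-4-one | CCCCCCCc1cc(OCc3ccccc3)cc2oc(CBr)cc(=O)c12 | intermediate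
9 | 5-bromobenzene-1,3-diol | Oc1cc(O)cc(Br)c1 | starting material
10 | 1,3-bis(benzyloxy)-5-bromobenzene | Brc1cc(OCc2ccccc2)cc(OCc2ccccc2)c1 | intermediate
11 | N-[2,4-bis(benzyloxy)-6-bromobenzylidene]-N-methylmethanaminium dichlorophosphate (not isolated) | C[N+](C)=Cc1c(Br)cc(OCc2ccccc2)cc1OCc1ccccc1.[O-]P(=O)(Cl)Cl | intermediate
12 | 2,4-bis(benzyloxy)-6-bromobenzaldehyde | O=Cc1c(Br)cc(OCc2ccccc2)cc1OCc1ccccc1 | intermediate
13 | 2,4-bis(benzyloxy)-6-bromobenzoic acid | OC(=O)c1c(Br)cc(OCc2ccccc2)cc1OCc1ccccc1 | intermediate
14 | benzyl 2,4-bis(benzyloxy)-6-bromobenzoate | O=C(OCc1ccccc1)c1c(Br)cc(OCc2ccccc2)cc1OCc1ccccc1 | intermediate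
15 | benzyl 2,4-bis(benzyloxy)-6-(4,4,5,5-tetramethyl-1,3,2-dioxaborolan-2-yl)benzoate | O=C(OCc1ccccc1)c1c(B2OC(C)(C)C(C)(C)O2)cc(OCc2ccccc2)cc1OCc1ccccc1 | intermediate
16 | benzyl 2,4-bis(benzyloxy)-6-{[7-(benzyloxy)-5-heptyl-4-oxo-4H-chromen-2-yl]methyl}benzoate | CCCCCCCc1cc(OCc3ccccc3)cc2oc(Cc3cc(OCc4ccccc4)cc(OCc4ccccc4)c3C(=O)OCc3ccccc3)cc(=O)c12 | intermediate
17 | siphulin | CCCCCCCc1cc(O)cc2oc(Cc3cc(O)cc(O)c3C(=O)O)cc(=O)c12 | target

Total step count: 13
Longest linear sequence: 8 steps (steps 1–6, 12, 13). The ring B branch (steps 7–11) joins at step 12.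

**Steps most likely to fail**

**Step 3 (key step).**
- **Risk:** Ring closure at the ortho carbon between the two oxygens may compete with closure next to the heptyl chain. Intermolecular O-acylation of the free phenol may also consume material.
- **Fallback:** It sets out from 1 and comes back at 5, and it closes the pyranone at oxygen instead of carbon.
  - C-Acetylation of 1 (AcOH, BF3·OEt2, 80 °C) goes para to one hydroxyl and next to the chain in 5-n-alkylresorcinols. It would give 1-(2-heptyl-4,6-dihydroxyphenyl)ethan-1-one F1, and any site isomer can be removed at this stage.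
  - Claisen condensation with diethyl oxalate (NaOEt, EtOH, reflux) would give ethyl 4-(2-heptyl-4,6-dihydroxyphenyl)-2,4-dioxobutanoate F2.
  - Acid (HCl, EtOH, reflux) would cyclodehydrate it through the only ortho hydroxyl to ethyl 5-heptyl-7-hydroxy-4-oxo-4H-chromene-2-carboxylate F3.
  - Hydrolysis (aq HCl, AcOH, reflux) returns 5.

**Step 12.**
- **Risk:** The electron-rich ortho-ester boronate may protodeboronate, and the bromide may hydrolyse or homocouple. Base may also deprotonate the doubly activated CH2 of the product, followed by over-alkylation or condensation onto the ester.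
- **Fallback:** It sets out from 7 and 14 and comes back at 17, forming the bond by carbonyl addition instead of cross-coupling.
  - Oxidation of 7 (Dess–Martin periodinane, CH2Cl2, rt) would give 7-(benzyloxy)-5-heptyl-4-oxo-4H-chromene-2-carbaldehyde F4.
  - Bromine–magnesium exchange on 14 (iPrMgCl·LiCl, THF, −30 °C), assisted by the ortho ester, would give benzyl 2,4-bis(benzyloxy)-6-(chloromagnesio)benzoate F5.
  - 1,2-Addition of F5 to F4, with lactonisation onto the neighbouring benzyl ester in the same flask, would give racemic 5,7-bis(benzyloxy)-3-[7-(benzyloxy)-5-heptyl-4-oxo-4H-chromen-2-yl]-2-benzofuran-1(3H)-one F6.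
  - Hydrogenolysis (H2, Pd/C, EtOAc–AcOH, rt) would cleave the three benzyl ethers and the doubly activated lactone C–O bond. This erases the stereocentre and gives 17 directly.

**Step 1.**
- **Risk:** A second addition at the remaining phenol, C-alkylation of the electron-rich ring, and a difficult separation from the excess diol are all possible.
- **Fallback:** It sets out from 1 and comes back at 4, replacing stoichiometric control by temporary protection.
  - Monoacylation of 1 (pivaloyl chloride, 1 equiv, pyridine, CH2Cl2, 0 °C; unreacted diol and diester are separable and recyclable) would give 3-heptyl-5-hydroxyphenyl 2,2-dimethylpropanoate F7. This has one nucleophilic oxygen and a less electron-rich ring.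
  - Oxa-Michael addition to 2 (1.1 equiv, DABCO 10 mol %, CH2Cl2) would give dimethyl (Z)-2-[3-(2,2-dimethylpropanoyloxy)-5-heptylphenoxy]but-2-enedioate F8.
  - The NaOH treatment of step 2 cleaves the aryl pivalate together with both methyl esters and gives 4.

**Further compounds**
F1 | step 3 | 1-(2-heptyl-4,6-dihydroxyphenyl)ethan-1-one | CCCCCCCc1cc(O)cc(O)c1C(C)=O
F2 | step 3 | ethyl 4-(2-heptyl-4,6-dihydroxyphenyl)-2,4-dioxobutanoate | CCCCCCCc1cc(O)cc(O)c1C(=O)CC(=O)C(=O)OCC
F3 | step 3 | ethyl 5-heptyl-7-hydroxy-4-oxo-4H-chromene-2-carboxylate | CCCCCCCc1cc(O)cc2oc(C(=O)OCC)cc(=O)c12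
F4 | step 12 | 7-(benzyloxy)-5-heptyl-4-oxo-4H-chromene-2-carbaldehyde | CCCCCCCc1cc(OCc3ccccc3)cc2oc(C=O)cc(=O)c12
F5 | step 12 | benzyl 2,4-bis(benzyloxy)-6-(chloromagnesio)benzoate | O=C(OCc1ccccc1)c1c([Mg]Cl)cc(OCc2ccccc2)cc1OCc1ccccc1
F6 | step 12 | racemic 5,7-bis(benzyloxy)-3-[7-(benzyloxy)-5-heptyl-4-oxo-4H-chromen-2-yl]-2-benzofuran-1(3H)-one | CCCCCCCc1cc(OCc3ccccc3)cc2oc(C3OC(=O)c4c3cc(OCc3ccccc3)cc4OCc3ccccc3)cc(=O)c12
F7 | step 1 | 3-heptyl-5-hydroxyphenyl 2,2-dimethylpropanoate | CCCCCCCc1cc(O)cc(OC(=O)C(C)(C)C)c1
F8 | step 1 | dimethyl (Z)-2-[3-(2,2-dimethylpropanoyloxy)-5-heptylphenoxy]but-2-enedioate | CCCCCCCc1cc(OC(=O)C(C)(C)C)cc(O/C(C(=O)OC)=C\C(=O)OC)c1
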